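## Analysis of the target

- Target **27** is a 2H-chromene: benzene ring A fused to pyran ring B through C4a and C8a, with O1, C2, C3=C4 completing ring B.
- Ring A is a hydroquinone (C5–OH, C8–OH) with an (E)-cinnamoyl group at C6 and hydrogen at C7. C5–OH lies between C4a and the ketone, so the molecule is also a 2'-hydroxychalcone.
- C2 is the only stereocentre and is (S). It is fully substituted: O1, C3, a methyl group and C1' of an (E)-4-hydroxy-4-methylpent-2-enyl chain. Nothing else in the molecule can relay or correct its configuration.
- The sensitive groups are the hydroquinone (air oxidation), the enone (conjugate addition, including closure of C5–OH to a flavanone), the tertiary allylic alcohol at C4' (ionises in acid) and the 2H-pyran. The pyran is an acid-labile styrenyl ether and can open reversibly by a 6π process under light or strong heat, which would racemise C2.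
- The difficulty is twofold. The quaternary ether stereocentre has two carbon substituents (CH3 and CH2R) that differ little in size. The tetrasubstituted, oxidation-prone ring A must then be completed without disturbing that centre.
- The strategy rests on C2 being a tertiary ether carbon next to C3. An epoxide across C2–C3 of a phenol allylated at C4a lets the C8a oxygen enter C2 with inversion. The hydroxyl left on C3 is later eliminated to give C3=C4.

## Retrosynthetic reasoning

**Hydroquinone last.** The two O–H groups of **27** are traced back to the methyl ethers of **25** through quinone **26**. The free hydroquinone and the 2'-hydroxychalcone are the most fragile functions, so they are released only at the end. Oxidative removal of both para methyl groups followed by mild reduction must not touch the enone, the tertiary alcohol or C2.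

**Side chain by cross-metathesis.** The C2'=C3' bond of **25** is cut to give the allyl compound **23** and the tertiary allylic alcohol **24**. An allyl group is a robust three-carbon handle, inert to acid, base and organometallics. The tertiary allylic alcohol would not survive the dehydration, the formylation or the acid of the earlier steps, so it is attached after them.

**Cinnamoyl group in three operations.** The ketone of **23** comes from the doubly activated alcohol **22**. The bond between its carbinol carbon and the styryl carbon is cut to aldehyde **19** and the styryl nucleophile **21**, made from **20**. The C6–CHO bond of **19** is cut back to chromene **17**. C6 is the only ring position para to one oxygen (O1) and ortho to another (C5–OMe), so an electrophilic formylation should go there. A direct Friedel–Crafts acylation would need Lewis acids that the chromene does not tolerate.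

**C3=C4 from a C3 hydroxyl.** Chromene **17** is derived from chroman-3-ol **15** by loss of the C3 hydroxyl and one C4 hydrogen. C2 has no hydrogen, so the elimination can only go toward C4.

**Key disconnection, O1–C2.** Chromanol **15** is opened at O1–C2 to the epoxy phenol **14**. Forward, the phenol attacks the fully substituted epoxide carbon in a 6-endo opening with inversion. The configuration of C2 is therefore fixed by the epoxide, and the C3 stereocentre serves as a temporary marker of how faithful the opening was.

**Epoxy phenol from a protected alkene.** Phenol **14** is released from silyl ether **13**, and **13** comes from alkene **12** by Shi epoxidation of the E-trisubstituted double bond.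
- The phenol must be masked during the epoxidation, because an electron-rich phenoxide would be oxidised and could open the epoxide 5-exo under the basic conditions.
- An acetal protecting group cannot be carried into the cyclisation. The acid needed to cleave an aryl methoxymethyl ether is stronger than the trisubstituted epoxide tolerates.
- The mask is therefore a silyl ether, removed with buffered fluoride before the acid step.

**Aryl–CH2 bond.** Silyl ether **12** comes from phenol **11**, and **11** from the methoxymethyl ether **10**. The bond between the arene and the side-chain CH2 of **10** is cut to the aryl anion **8**/**9**, formed from **7**, and the allylic bromide **5**. The methoxymethyl group is used here because it directs lithiation to the single position between two oxygens. A silyl ether could not do this without migrating.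

**Alkene geometry.** Bromide **5** comes from alcohol **4**. The E-trisubstituted alkene of **4** is traced to alkyne **1** by syn-carbometalation (Negishi carboalumination via **2** and **3**) and one-carbon extension. This fixes the geometry that the epoxidation later turns into the configuration of C2. Ether **7** is the protected form of phenol **6**.

## Alternatives that were turned down

**Alternative 1: aryne annulation with a chiral-pool lactone.**
- Disconnection: both bonds joining ring B to ring A (C8a–O1 and C4–C4a) are cut at once.
- Forward key step: 3,6-dimethoxybenzyne A3, generated with fluoride, is attacked by the tertiary alkoxide of (S)-mevalonolactone A2. The resulting aryl anion closes onto the lactone carbonyl, giving chromanone A1 with a freed hydroxyethyl arm.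
- For: A3 is symmetrical, so there is no regiochemical question. The stereocentre is taken intact from A2; no bond to it is made or broken.
- Against: A2 is the unnatural antipode and must itself be made enantioselectively. A hindered tertiary alkoxide that is also a β-hydroxy ester can fragment by retro-aldol cleavage. The acidic lactone α-hydrogens can quench the aryl anion before it acylates.
- Against, end-game: A1 still needs the C4 ketone converted to C3=C4, a two-carbon arm built up to the five-carbon E-allylic alcohol, C6 acylation on a ring deactivated by that ketone, and demethylation.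
- Comparison: on configurational security of C2 this route is stronger than the chosen one, since nothing can erode a chiral-pool centre. The chosen route offers cheap achiral inputs, a stereocentre set by a catalyst and transferred stereospecifically, and an allyl handle that is one step from the finished side chain.

**Alternative 2: gold-catalysed hydroarylation of a tertiary aryl propargyl ether.**
- Disconnection: C4–C4a.
- Forward key step: under cationic gold catalysis the terminal alkyne of ether A5 is attacked 6-endo by the arene carbon ortho to the ether oxygen. This gives chromene A4 with C3=C4 and the C6 aldehyde already present.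
- For: no dehydration step and no formylation on an acid-sensitive chromene are needed; on this point it is stronger than the chosen route. The side-chain carbons are also complete.
- Against: the difficulty moves into A5. An enantiopure aryl ether at a fully substituted propargylic carbon must be made by arylating a hindered tertiary alkoxide, and that alkoxide needs a multistep enantioselective preparation.
- Against, key step: the tertiary propargylic C–O bond of A5 can ionise under gold catalysis, which would racemise the only stereocentre. A5 also carries a second, internal alkyne that competes for the catalyst.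
- Against, end-game: the side-chain alkyne of A4 must be reduced to the E-alkene in the presence of an enone, which is not a trivial chemoselectivity problem.
- Comparison: the chosen route sets C2 by Shi epoxidation of a simple alkene and transfers it by a stereospecific opening, and its side chain needs no redox adjustment.

**Alternative 3: Dötz benzannulation that builds ring A last.**
- Disconnection: three bonds of ring A (C7–C8, C5–C6, C4a–C5).
- Forward key step: the pentacarbonylchromium dihydropyranyl(methoxy)carbene A7, one of its carbonyl ligands and the terminal alkyne A8 combine on warming to give the 5-hydroxy-8-methoxychroman A6.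
- For: it is the most convergent plan. It differentiates C5–OH from C8–OMe, places the C6 carbon substituent regioselectively next to the phenol, and carries the complete side chain, so neither an electrophilic substitution on a chromene nor a cross-metathesis is needed. On these points it is stronger.
- Against: it needs stoichiometric chromium. A7 requires a 2,2-disubstituted dihydropyran with the stereocentre and the oxidised side chain already in place, metalated at its vinylic position; this is a long sequence from a chiral-pool tertiary alcohol.
- Against, key step: an alkyne bearing a propargylic silyloxy group and a styryl unit is prone to side channels of the benzannulation.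
- Against, end-game: A6 is a chroman, so C3=C4 must be introduced by a late benzylic dehydrogenation in the presence of an allylic side chain and two silyl ethers. The C8 methyl ether still has to be removed oxidatively.
- Comparison: the chosen route is less convergent but uses no stoichiometric transition metal, reaches its key precursor by standard steps, and obtains C3=C4 by a regiochemically unambiguous elimination.

Key step: step 9

## Route

Assumption: the commercial D-fructose-derived Shi ketone is taken to deliver oxygen to alkene **12** on the same face as it does for other (E)-trisubstituted alkenes, which corresponds to the (2R,3R) epoxide **13**.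

Step 1
Reactants: 1 pent-1-en-4-yne
Product: 4 (2E)-3-methylhexa-2,5-dien-1-ol, via alkenylalane 2 (not isolated), via lithium alanate 3 (not isolated)
Conditions: AlMe3, Cp2ZrCl2 (20 mol %), CH2Cl2, 0 °C to rt; n-BuLi, THF–hexane, −78 °C; (CH2O)n, −78 °C to rt; aq. HCl
Reagents that add atoms: trimethylaluminium, C[Al](C)C; formaldehyde (as paraformaldehyde), C=O
Why: Negishi zirconium-catalysed carboalumination adds methyl and aluminium syn across the terminal alkyne (methyl to the internal carbon), which fixes the E geometry; the alanate then adds to formaldehyde with retention. The isolated terminal alkene is carbometalated far more slowly than the alkyne.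

Step 2
Reactants: 4 (2E)-3-methylhexa-2,5-dien-1-ol
Product: 5 (2E)-1-bromo-3-methylhexa-2,5-diene
Conditions: PBr3, Et2O, −10 °C
Reagents that add atoms: phosphorus tribromide, BrP(Br)Br
Why: Standard conversion of a primary allylic alcohol into the bromide; at low temperature the primary bromide forms without allylic transposition or loss of alkene geometry. The bromide is used crude.

Step 3
Reactants: 6 2,5-dimethoxyphenol
Product: 7 1,4-dimethoxy-2-(methoxymethoxy)benzene
Conditions: MOMCl, i-Pr2NEt, CH2Cl2, 0 °C to rt
Reagents that add atoms: chloromethyl methyl ether, COCCl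
Why: Routine O-alkylation of a phenol; the acetal oxygen is installed as the directing group for the next step.

Step 4
Reactants: 7 1,4-dimethoxy-2-(methoxymethoxy)benzene; 5 (2E)-1-bromo-3-methylhexa-2,5-diene
Product: 10 1,4-dimethoxy-2-(methoxymethoxy)-3-[(2E)-3-methylhexa-2,5-dien-1-yl]benzene, via aryllithium 8 (not isolated), via arylcopper 9 (not isolated)
Conditions: n-BuLi, THF, 0 °C; CuI, −78 to −30 °C; then 5, −78 °C to rt
Reagents that add atoms: none
Why: Directed ortho-metalation takes place at the one position flanked by the acetal oxygen and a methoxy group. The arylcopper then displaces the primary allylic bromide at the unsubstituted terminus, because attack at the other end would create a quaternary carbon, and the E alkene is retained.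

Step 5
Reactants: 10 1,4-dimethoxy-2-(methoxymethoxy)-3-[(2E)-3-methylhexa-2,5-dien-1-yl]benzene
Product: 11 3,6-dimethoxy-2-[(2E)-3-methylhexa-2,5-dien-1-yl]phenol
Conditions: aq. HCl (2 M), MeOH, rt
Reagents that add atoms: none
Why: Acid-catalysed acetal exchange removes the methoxymethyl group while the molecule has no epoxide. Dilute acid at room temperature does not add to the trisubstituted alkene or close the chroman.

Step 6
Reactants: 11 3,6-dimethoxy-2-[(2E)-3-methylhexa-2,5-dien-1-yl]phenol
Product: 12 tert-butyl{3,6-dimethoxy-2-[(2E)-3-methylhexa-2,5-dien-1-yl]phenoxy}dimethylsilane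
Conditions: TBSCl, imidazole, DMF, rt
Reagents that add atoms: tert-butyl(chloro)dimethylsilane, CC(C)(C)[Si](C)(C)Cl
Why: Silylation of the phenol gives a mask that survives the buffered oxidation of step 7 and is later removed by fluoride without acid. The two ortho substituents make the aryl silyl ether resistant to the carbonate buffer.

Step 7
Reactants: 12 tert-butyl{3,6-dimethoxy-2-[(2E)-3-methylhexa-2,5-dien-1-yl]phenoxy}dimethylsilane
Product: 13 tert-butyl(3,6-dimethoxy-2-{[(2R,3R)-3-methyl-3-(prop-2-en-1-yl)oxiran-2-yl]methyl}phenoxy)dimethylsilane
Conditions: 1,2:4,5-di-O-isopropylidene-β-D-erythro-2,3-hexodiulo-2,6-pyranose (30 mol %), KHSO5 (as the triple salt 2KHSO5·KHSO4·K2SO4), K2CO3, Bu4NHSO4, MeCN–CH2(OMe)2, aq. Na2B4O7/Na2(H2EDTA) buffer (pH 10.5), 0 °C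
Reagents that add atoms: potassium peroxymonosulfate, [K+].[O-]S(=O)(=O)OO
Why: Shi epoxidation: the chiral dioxirane transfers oxygen through a spiro transition state to one face of the E-trisubstituted alkene, setting both epoxide carbons as (R) under catalyst control. The electron-poor monosubstituted terminal alkene reacts much more slowly and the phenol is masked.

Step 8
Reactants: 13 tert-butyl(3,6-dimethoxy-2-{[(2R,3R)-3-methyl-3-(prop-2-en-1-yl)oxiran-2-yl]methyl}phenoxy)dimethylsilane
Product: 14 3,6-dimethoxy-2-{[(2R,3R)-3-methyl-3-(prop-2-en-1-yl)oxiran-2-yl]methyl}phenol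
Conditions: Bu4NF, AcOH, THF, 0 °C
Reagents that add atoms: none
Why: Fluoride cleaves the aryl silyl ether within minutes; the acetic acid buffer keeps the product as the neutral phenol, so base-induced 5-exo opening of the epoxide does not start. The crude phenol is taken on without chromatography.

Step 9
Reactants: 14 3,6-dimethoxy-2-{[(2R,3R)-3-methyl-3-(prop-2-en-1-yl)oxiran-2-yl]methyl}phenol
Product: 15 (2S,3R)-5,8-dimethoxy-2-methyl-2-(prop-2-en-1-yl)-3,4-dihydro-2H-chromen-3-ol
Conditions: camphor-10-sulfonic acid (10 mol %), CH2Cl2, −20 to 0 °C
Reagents that add atoms: none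
Why: The sulfonic acid protonates the epoxide oxygen; the C–O bond to the fully substituted carbon lengthens because that carbon carries positive charge best, and the C8a hydroxyl attacks it from the rear before a free cation forms, making O1–C2 with inversion. The closest known reaction type is the acid-catalysed cyclisation of ortho-(2,3-epoxy-3-methylalkyl)phenols to 2,2-disubstituted chroman-3-ols. Ring B closes in the 6-endo-tet mode; the competing 5-exo attack at the secondary carbon would give a dihydrobenzofuran and is electronically disfavoured under acid. The new stereocentre C2 is substrate-controlled: the (3R) epoxide carbon set in step 7 is inverted to (S), while C3 keeps its C–O bond and stays (R). The step needs endo regioselectivity and SN2-like timing, and the tertiary epoxide terminus, the low temperature and the weakly ionising solvent secure both. Any leakage through an open cation would appear as the (2R,3R) diastereomer, which can be removed here because C3 is still a stereocentre. Only one hydroxyl is free, the flanking methoxy oxygen is a far weaker nucleophile, and the terminal alkene is not attacked under these conditions.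

Step 10
Reactants: 15 (2S,3R)-5,8-dimethoxy-2-methyl-2-(prop-2-en-1-yl)-3,4-dihydro-2H-chromen-3-ol
Product: 17 (2S)-5,8-dimethoxy-2-methyl-2-(prop-2-en-1-yl)-2H-chromene, via sulfamate ester 16 (not isolated)
Conditions: Burgess reagent (MeO2CN–SO2N+Et3), toluene, rt then 60 °C
Reagents that add atoms: none
Why: Burgess dehydration: the secondary alcohol forms a sulfamate that undergoes thermal syn-elimination. C2 has no hydrogen, so only a C4 hydrogen can be lost and C3=C4 results; the non-ionising mechanism leaves C2 untouched.

Step 11
Reactants: 17 (2S)-5,8-dimethoxy-2-methyl-2-(prop-2-en-1-yl)-2H-chromene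
Product: 19 (2S)-5,8-dimethoxy-2-methyl-2-(prop-2-en-1-yl)-2H-chromene-6-carbaldehyde, via iminium salt 18 (not isolated)
Conditions: POCl3, DMF, 0 to 45 °C; aq. NaOAc
Reagents that add atoms: N,N-dimethylformamide, CN(C)C=O; water, O
Why: Vilsmeier–Haack formylation: the chloroiminium ion attacks C6, the only ring position para to one oxygen (O1) and ortho to another (C5–OMe), as in the formylation of 1,2,4-trialkoxybenzenes. C7 is para only to carbon, and the temperature is kept low to spare the chromene.

Step 12
Reactants: 19 (2S)-5,8-dimethoxy-2-methyl-2-(prop-2-en-1-yl)-2H-chromene-6-carbaldehyde; 20 (E)-(2-bromoethenyl)benzene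
Product: 22 (1RS,2E)-1-[(2S)-5,8-dimethoxy-2-methyl-2-(prop-2-en-1-yl)-2H-chromen-6-yl]-3-phenylprop-2-en-1-ol, via styrylmagnesium bromide 21 (not isolated)
Conditions: 20, Mg, THF; then 19, THF, −20 to 0 °C; aq. NH4Cl
Reagents that add atoms: none
Why: Grignard addition of an alkenylmagnesium halide to an aryl aldehyde. The new carbinol centre is formed as a mixture, which is irrelevant because it is oxidised in the next step.

Step 13
Reactants: 22 (1RS,2E)-1-[(2S)-5,8-dimethoxy-2-methyl-2-(prop-2-en-1-yl)-2H-chromen-6-yl]-3-phenylprop-2-en-1-ol
Product: 23 (2E)-1-[(2S)-5,8-dimethoxy-2-methyl-2-(prop-2-en-1-yl)-2H-chromen-6-yl]-3-phenylprop-2-en-1-one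
Conditions: MnO2, CH2Cl2, rt
Reagents that add atoms: none
Why: MnO2 selectively oxidises an alcohol that is both benzylic and allylic; the conjugated enone settles in the E form. Nothing else in the molecule is oxidised by this reagent.

Step 14
Reactants: 23 (2E)-1-[(2S)-5,8-dimethoxy-2-methyl-2-(prop-2-en-1-yl)-2H-chromen-6-yl]-3-phenylprop-2-en-1-one; 24 2-methylbut-3-en-2-ol
Product: 25 (2E)-1-{(2S)-2-[(2E)-4-hydroxy-4-methylpent-2-en-1-yl]-5,8-dimethoxy-2-methyl-2H-chromen-6-yl}-3-phenylprop-2-en-1-one
Conditions: 24 (10 equiv), second-generation Hoveyda–Grubbs catalyst (H2IMes)Cl2Ru(=CH-C6H4-2-O-i-Pr) (5 mol %), CH2Cl2, 40 °C, exclusion of light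
Reagents that add atoms: none
Why: Olefin cross-metathesis between the terminal allyl group and an excess of a hindered tertiary allylic alcohol that homodimerises slowly; the new disubstituted alkene forms E under thermodynamic control. The ring alkene C3=C4 next to the quaternary C2 and the electron-poor enone do not take part.

Step 15
Reactants: 25 (2E)-1-{(2S)-2-[(2E)-4-hydroxy-4-methylpent-2-en-1-yl]-5,8-dimethoxy-2-methyl-2H-chromen-6-yl}-3-phenylprop-2-en-1-one
Product: 27 (2E)-1-{(2S)-5,8-dihydroxy-2-[(2E)-4-hydroxy-4-methylpent-2-en-1-yl]-2-methyl-2H-chromen-6-yl}-3-phenylprop-2-en-1-one, via quinone 26 (not isolated)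
Conditions: (NH4)2Ce(NO3)6, MeCN–H2O, 0 °C; then aq. Na2S2O4, EtOAc, rt, under argon
Reagents that add atoms: water, O
Why: Oxidative demethylation of a para-dimethoxyarene by tetravalent cerium: water adds at the two methoxy-bearing carbons of the radical cation and methanol leaves, giving the para-quinone. Dithionite reduces the quinone at once to the hydroquinone under near-neutral conditions, which spare the enone, the tertiary alcohol and C2.

## Compound list

1 | pent-1-en-4-yne | C=CCC#C | starting material
2 | dimethyl[(1E)-2-methylpenta-1,4-dien-1-yl]alumane | C[Al](C)/C=C(\C)CC=C | intermediate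
3 | lithium butyl(dimethyl)[(1E)-2-methylpenta-1,4-dien-1-yl]aluminate | [Li+].CCCC[Al-](C)(C)/C=C(\C)CC=C | intermediate
4 | (2E)-3-methylhexa-2,5-dien-1-ol | OC/C=C(\C)CC=C | intermediate
5 | (2E)-1-bromo-3-methylhexa-2,5-diene | BrC/C=C(\C)CC=C | intermediate
6 | 2,5-dimethoxyphenol | COc1ccc(OC)c(O)c1 | starting material
7 | 1,4-dimethoxy-2-(methoxymethoxy)benzene | COCOc1cc(OC)ccc1OC | intermediate
8 | [3,6-dimethoxy-2-(methoxymethoxy)phenyl]lithium | [Li]c1c(OC)ccc(OC)c1OCOC | intermediate
9 | [3,6-dimethoxy-2-(methoxymethoxy)phenyl]copper | [Cu]c1c(OC)ccc(OC)c1OCOC | intermediate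
10 | 1,4-dimethoxy-2-(methoxymethoxy)-3-[(2E)-3-methylhexa-2,5-dien-1-yl]benzene | COCOc1c(OC)ccc(OC)c1C/C=C(\C)CC=C | intermediate
11 | 3,6-dimethoxy-2-[(2E)-3-methylhexa-2,5-dien-1-yl]phenol | COc1ccc(OC)c(C/C=C(\C)CC=C)c1O | intermediate
12 | tert-butyl{3,6-dimethoxy-2-[(2E)-3-methylhexa-2,5-dien-1-yl]phenoxy}dimethylsilane | COc1ccc(OC)c(C/C=C(\C)CC=C)c1O[Si](C)(C)C(C)(C)C | intermediate
13 | tert-butyl(3,6-dimethoxy-2-{[(2R,3R)-3-methyl-3-(prop-2-en-1-yl)oxiran-2-yl]methyl}phenoxy)dimethylsilane | COc1ccc(OC)c(C[C@H]2O[C@]2(C)CC=C)c1O[Si](C)(C)C(C)(C)C | intermediate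
14 | 3,6-dimethoxy-2-{[(2R,3R)-3-methyl-3-(prop-2-en-1-yl)oxiran-2-yl]methyl}phenol | COc1ccc(OC)c(C[C@H]2O[C@]2(C)CC=C)c1O | intermediate
15 | (2S,3R)-5,8-dimethoxy-2-methyl-2-(prop-2-en-1-yl)-3,4-dihydro-2H-chromen-3-ol | C=CC[C@@]1(C)[C@H](O)Cc2c(OC)ccc(OC)c2O1 | intermediate
16 | triethylammonium {[(2S,3R)-5,8-dimethoxy-2-methyl-2-(prop-2-en-1-yl)-3,4-dihydro-2H-chromen-3-yl]oxysulfonyl}(methoxycarbonyl)azanide | C=CC[C@@]1(C)[C@H](OS(=O)(=O)[N-]C(=O)OC)Cc2c(OC)ccc(OC)c2O1.CC[NH+](CC)CC | intermediate
17 | (2S)-5,8-dimethoxy-2-methyl-2-(prop-2-en-1-yl)-2H-chromene | C=CC[C@@]1(C)C=Cc2c(OC)ccc(OC)c2O1 | intermediate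
18 | {[(2S)-5,8-dimethoxy-2-methyl-2-(prop-2-en-1-yl)-2H-chromen-6-yl]methylidene}dimethylammonium dichlorophosphate | C=CC[C@@]1(C)C=Cc2c(OC)c(C=[N+](C)C)cc(OC)c2O1.[O-]P(=O)(Cl)Cl | intermediate
19 | (2S)-5,8-dimethoxy-2-methyl-2-(prop-2-en-1-yl)-2H-chromene-6-carbaldehyde | C=CC[C@@]1(C)C=Cc2c(OC)c(C=O)cc(OC)c2O1 | intermediate
20 | (E)-(2-bromoethenyl)benzene | Br/C=C/c1ccccc1 | starting material
21 | bromo[(E)-2-phenylethenyl]magnesium | Br[Mg]/C=C/c1ccccc1 | intermediate
22 | (1RS,2E)-1-[(2S)-5,8-dimethoxy-2-methyl-2-(prop-2-en-1-yl)-2H-chromen-6-yl]-3-phenylprop-2-en-1-ol (carbinol centre undefined) | C=CC[C@@]1(C)C=Cc2c(OC)c(C(O)/C=C/c3ccccc3)cc(OC)c2O1 | intermediate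
23 | (2E)-1-[(2S)-5,8-dimethoxy-2-methyl-2-(prop-2-en-1-yl)-2H-chromen-6-yl]-3-phenylprop-2-en-1-one | C=CC[C@@]1(C)C=Cc2c(OC)c(C(=O)/C=C/c3ccccc3)cc(OC)c2O1 | intermediate
24 | 2-methylbut-3-en-2-ol | CC(C)(O)C=C | starting material
25 | (2E)-1-{(2S)-2-[(2E)-4-hydroxy-4-methylpent-2-en-1-yl]-5,8-dimethoxy-2-methyl-2H-chromen-6-yl}-3-phenylprop-2-en-1-one | CC(C)(O)/C=C/C[C@@]1(C)C=Cc2c(OC)c(C(=O)/C=C/c3ccccc3)cc(OC)c2O1 | intermediate
26 | (2S)-2-[(2E)-4-hydroxy-4-methylpent-2-en-1-yl]-2-methyl-6-[(2E)-3-phenylprop-2-enoyl]-2H-chromene-5,8-dione | CC(C)(O)/C=C/C[C@@]1(C)C=CC2=C(O1)C(=O)C=C(C(=O)/C=C/c3ccccc3)C2=O | intermediate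
27 | (2E)-1-{(2S)-5,8-dihydroxy-2-[(2E)-4-hydroxy-4-methylpent-2-en-1-yl]-2-methyl-2H-chromen-6-yl}-3-phenylprop-2-en-1-one | CC(C)(O)/C=C/C[C@@]1(C)C=Cc2c(O)c(C(=O)/C=C/c3ccccc3)cc(O)c2O1 | target

## Step count and least certain steps

Total: 15 steps. The longest linear sequence is 14 steps (steps 1, 2 and 4 to 15, from **1**); the branch from **6** joins after one step (step 3). From step 10 on, every chromene should be kept away from light and strong heat, so that reversible electrocyclic opening of ring B cannot erode C2.

**Step 9 (key step).** The most likely failure is partial ionisation of the protonated epoxide to an open tertiary cation before the phenol arrives. That would lower the configurational purity at C2. Competing 5-exo attack at the secondary carbon is the second concern. Both arise because the same charge build-up that directs attack to the tertiary carbon also loosens it.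

The fallback gives up the asymmetric ring closure. It sets out from phenol **11** and returns to the route at chromene **17**. Treating **11** with DDQ in benzene at 80 °C removes a benzylic hydride, and the resulting ortho-quinone methide closes by oxa-6π-electrocyclisation to racemic (2RS)-5,8-dimethoxy-2-methyl-2-(prop-2-en-1-yl)-2H-chromene F1. This is the known oxidative cyclisation of ortho-(3,3-disubstituted allyl)phenols. The enantiomers of F1 would be separated by preparative chromatography on a cellulose tris(3,5-dimethylphenylcarbamate) phase, and the (S) enantiomer is **17**. Half of the material is lost, but steps 5 to 10 are replaced by one reaction and a separation.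

**Step 15.** The acyl group makes ring A a poorer electron donor, so oxidation by tetravalent cerium may be slow. The acidic oxidant can then ionise the tertiary allylic alcohol or the C2–O1 bond, and the electrophilic acylquinone can add water before it is reduced.

The fallback removes the two methyl groups one at a time and oxidises under milder conditions. It sets out from **23** and returns at quinone **26**.
- BCl3 in CH2Cl2 at −78 °C cleaves only the C5 methyl ether, which is chelated to the ketone. This gives (2E)-1-[(2S)-5-hydroxy-8-methoxy-2-methyl-2-(prop-2-en-1-yl)-2H-chromen-6-yl]-3-phenylprop-2-en-1-one F2.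
- Cross-metathesis with **24**, as in step 14, gives (2E)-1-{(2S)-5-hydroxy-2-[(2E)-4-hydroxy-4-methylpent-2-en-1-yl]-8-methoxy-2-methyl-2H-chromen-6-yl}-3-phenylprop-2-en-1-one F3.
- PhI(OAc)2 in aqueous MeCN at 0 °C oxidises this para-methoxyphenol to **26** without strong acid.
- **26** is reduced with Na2S2O4 to **27** as in step 15.

**Step 11.** The chloroiminium ion may attack the electron-rich C3=C4 bond in competition with C6, or the acid released may open the tertiary allylic ether of ring B.

The fallback formylates before the double bond exists. It sets out from chromanol **15** and returns at aldehyde **19**.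
- MsCl and Et3N in CH2Cl2 at 0 °C give (2S,3R)-5,8-dimethoxy-2-methyl-2-(prop-2-en-1-yl)-3,4-dihydro-2H-chromen-3-yl methanesulfonate F4.
- POCl3/DMF then formylates C6 of this saturated chroman through {[(2S,3R)-3-(methanesulfonyloxy)-5,8-dimethoxy-2-methyl-2-(prop-2-en-1-yl)-3,4-dihydro-2H-chromen-6-yl]methylidene}dimethylammonium dichlorophosphate F5. Aqueous NaOAc work-up gives (2S,3R)-6-formyl-5,8-dimethoxy-2-methyl-2-(prop-2-en-1-yl)-3,4-dihydro-2H-chromen-3-yl methanesulfonate F6.
- DBU in toluene at 90 °C eliminates the mesylate anti toward the benzylic C4 and gives **19**.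

**Step 10.** The sulfamate sits on a hindered carbon next to the quaternary C2. Elimination may be slow, and ionisation with a 1,2-shift from C2 or substitution at C3 may compete.

The fallback avoids any leaving group at C3. It sets out from **15** and returns at **17**.
- Dess–Martin periodinane with NaHCO3 in CH2Cl2 gives (2S)-5,8-dimethoxy-2-methyl-2-(prop-2-en-1-yl)-2H-chromen-3(4H)-one F7. It can enolise only toward C4.
- Tf2O and 2,6-di-tert-butyl-4-methylpyridine in CH2Cl2 at 0 °C give (2S)-5,8-dimethoxy-2-methyl-2-(prop-2-en-1-yl)-2H-chromen-3-yl trifluoromethanesulfonate F8.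
- Pd(OAc)2, PPh3, Bu3N and HCO2H in DMF at 60 °C replace the triflate by hydrogen and give **17**.

## Further compounds

F1 | step 9 | (2RS)-5,8-dimethoxy-2-methyl-2-(prop-2-en-1-yl)-2H-chromene | C=CCC1(C)C=Cc2c(OC)ccc(OC)c2O1
F2 | step 15 | (2E)-1-[(2S)-5-hydroxy-8-methoxy-2-methyl-2-(prop-2-en-1-yl)-2H-chromen-6-yl]-3-phenylprop-2-en-1-one | C=CC[C@@]1(C)C=Cc2c(O)c(C(=O)/C=C/c3ccccc3)cc(OC)c2O1
F3 | step 15 | (2E)-1-{(2S)-5-hydroxy-2-[(2E)-4-hydroxy-4-methylpent-2-en-1-yl]-8-methoxy-2-methyl-2H-chromen-6-yl}-3-phenylprop-2-en-1-one | CC(C)(O)/C=C/C[C@@]1(C)C=Cc2c(O)c(C(=O)/C=C/c3ccccc3)cc(OC)c2O1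
F4 | step 11 | (2S,3R)-5,8-dimethoxy-2-methyl-2-(prop-2-en-1-yl)-3,4-dihydro-2H-chromen-3-yl methanesulfonate | C=CC[C@@]1(C)[C@H](OS(C)(=O)=O)Cc2c(OC)ccc(OC)c2O1
F5 | step 11 | {[(2S,3R)-3-(methanesulfonyloxy)-5,8-dimethoxy-2-methyl-2-(prop-2-en-1-yl)-3,4-dihydro-2H-chromen-6-yl]methylidene}dimethylammonium dichlorophosphate | C=CC[C@@]1(C)[C@H](OS(C)(=O)=O)Cc2c(OC)c(C=[N+](C)C)cc(OC)c2O1.[O-]P(=O)(Cl)Cl
F6 | step 11 | (2S,3R)-6-formyl-5,8-dimethoxy-2-methyl-2-(prop-2-en-1-yl)-3,4-dihydro-2H-chromen-3-yl methanesulfonate | C=CC[C@@]1(C)[C@H](OS(C)(=O)=O)Cc2c(OC)c(C=O)cc(OC)c2O1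
F7 | step 10 | (2S)-5,8-dimethoxy-2-methyl-2-(prop-2-en-1-yl)-2H-chromen-3(4H)-one | C=CC[C@@]1(C)C(=O)Cc2c(OC)ccc(OC)c2O1
F8 | step 10 | (2S)-5,8-dimethoxy-2-methyl-2-(prop-2-en-1-yl)-2H-chromen-3-yl trifluoromethanesulfonate | C=CC[C@@]1(C)C(OS(=O)(=O)C(F)(F)F)=Cc2c(OC)ccc(OC)c2O1
A1 | alternative 1 | (2S)-2-(2-hydroxyethyl)-5,8-dimethoxy-2-methyl-2,3-dihydro-4H-chromen-4-one | OCC[C@@]1(C)CC(=O)c2c(OC)ccc(OC)c2O1
A2 | alternative 1 | (S)-mevalonolactone, (4S)-4-hydroxy-4-methyloxan-2-one | C[C@]1(O)CCOC(=O)C1
A3 | alternative 1 | 3,6-dimethoxybenzyne (1,4-dimethoxy-2,3-didehydrobenzene) | COC1=CC=C(OC)C#C1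
A4 | alternative 2 | (2S)-2-[4-(tert-butyldimethylsilyloxy)-4-methylpent-2-yn-1-yl]-5,8-dimethoxy-2-methyl-2H-chromene-6-carbaldehyde | CC(C)(C)[Si](C)(C)OC(C)(C)C#CC[C@@]1(C)C=Cc2c(OC)c(C=O)cc(OC)c2O1
A5 | alternative 2 | 4-{[(3S)-7-(tert-butyldimethylsilyloxy)-3,7-dimethylocta-1,5-diyn-3-yl]oxy}-2,5-dimethoxybenzaldehyde | CC(C)(C)[Si](C)(C)OC(C)(C)C#CC[C@@](C)(C#C)Oc1cc(OC)c(C=O)cc1OC
A6 | alternative 3 | (2R)-6-[(1RS,2E)-1-(tert-butyldimethylsilyloxy)-3-phenylprop-2-en-1-yl]-8-methoxy-2-methyl-2-[(2E)-4-methyl-4-(triethylsilyloxy)pent-2-en-1-yl]-3,4-dihydro-2H-chromen-5-ol | CC[Si](CC)(CC)OC(C)(C)/C=C/C[C@@]1(C)CCc2c(O)c(C(O[Si](C)(C)C(C)(C)C)/C=C/c3ccccc3)cc(OC)c2O1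
A7 | alternative 3 | pentacarbonyl(methoxy{(2R)-2-methyl-2-[(2E)-4-methyl-4-(triethylsilyloxy)pent-2-en-1-yl]-3,4-dihydro-2H-pyran-6-yl}methylidene)chromium | COC(=[Cr](=C=O)(=C=O)(=C=O)(=C=O)=C=O)C1=CCC[C@](C)(C/C=C/C(C)(C)O[Si](CC)(CC)CC)O1
A8 | alternative 3 | tert-butyldimethyl{[(1E,3RS)-1-phenylpent-1-en-4-yn-3-yl]oxy}silane | C#CC(O[Si](C)(C)C(C)(C)C)/C=C/c1ccccc1
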